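## Retrosynthetic overview

1. The target acid (20) comes from its methyl ester (19) by SN2 O‑demethylation.
2. 19 comes from an intramolecular Diels–Alder reaction (IMDA) of the linear (2E,4Z,6S,7E,9E,11E,13E)-hexaene ester 18. The cyclohexene and the cyclopentene form together in this one step (bonds C3a–C7a and C4–C5), and the single C6 stereocenter sets the other four.
3. 18 comes from β,γ‑unsaturated aldehyde 11 by a Still–Gennari olefination (Z‑C4=C5) and then a Wittig olefination (E‑C2=C3).
4. 11 comes from aldehyde 4 by two formyl‑ylide Wittig homologations and a cinnamylphosphonate HWE reaction.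
5. 4 comes from (R)-Roche ester 1, the only source of chirality.

Assumption: the SMILES is read as the (1R,3aR,4R,5S,7aS) trans‑fused tetrahydroindene (my own CIP assignment). Phosphonate 14 is not assumed to be purchasable and is made in one step (step 8).

## Route

**Step 1**
Reactants: 1, methyl (R)-3-hydroxy-2-methylpropanoate; 2, tert‑butyldimethylsilyl chloride
Product: 3, methyl (R)-3-[(tert‑butyldimethylsilyl)oxy]-2-methylpropanoate
Conditions: TBSCl, imidazole, DMF, 0 °C → rt
Reagents that add atoms: TBSCl (2), CC(C)(C)[Si](C)(C)Cl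
Why: Imidazole‑promoted O‑silylation of the primary alcohol; the stereocenter is not touched.

**Step 2**
Reactants: 3
Product: 4, (R)-3-[(tert‑butyldimethylsilyl)oxy]-2-methylpropanal
Conditions: DIBAL‑H (1.05 eq), CH2Cl2, −78 °C; Rochelle salt work‑up; used crude
Reagents that add atoms: none
Why: Partial ester reduction; the tetrahedral aluminium hemiacetal is stable at −78 °C and releases the aldehyde only on work‑up, and with no base present the α‑stereocenter is retained.

**Step 3**
Reactants: 4; 5, 2-(triphenylphosphoranylidene)propanal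
Product: 6, (S,E)-5-[(tert‑butyldimethylsilyl)oxy]-2,4-dimethylpent-2-enal
Conditions: 5 (1.2 eq), PhMe, 85 °C
Reagents that add atoms: 5, CC(C=O)=P(c1ccccc1)(c1ccccc1)c1ccccc1
Why: Wittig olefination with a stabilised formyl ylide gives the (E)-trisubstituted enal; the product enal is much less electrophilic than 4, so homologation stops after one unit, and the neutral conditions preserve the α‑stereocenter.

**Step 4**
Reactants: 6; 5
Product: 7, (2E,4E,6S)-7-[(tert‑butyldimethylsilyl)oxy]-2,4,6-trimethylhepta-2,4-dienal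
Conditions: 5 (2 eq), PhMe, 110 °C, 24–36 h
Reagents that add atoms: 5, CC(C=O)=P(c1ccccc1)(c1ccccc1)c1ccccc1
Why: Second stabilised‑ylide Wittig homologation under forcing conditions, E‑selective under thermodynamic control; the stereocenter is now allylic to a non‑acidic position and is unaffected.

**Step 5**
Reactants: 7; 8, diethyl [(E)-3-phenylprop-2-en-1-yl]phosphonate
Product: 9, tert‑butyldimethyl{[(2S,3E,5E,7E,9E)-2,4,6-trimethyl-10-phenyldeca-3,5,7,9-tetraen-1-yl]oxy}silane
Conditions: 8, LiHMDS, THF, −78 °C; then 7, −78 → 0 °C; dark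
Reagents that add atoms: 8, CCOP(=O)(OCC)C/C=C/c1ccccc1
Why: Horner–Wadsworth–Emmons olefination with an allylic phosphonate gives the new C7=C8 bond E‑selectively and completes the all‑E phenyltetraene.

**Step 6**
Reactants: 9
Product: 10, (2S,3E,5E,7E,9E)-2,4,6-trimethyl-10-phenyldeca-3,5,7,9-tetraen-1-ol
Conditions: TBAF, THF, 0 °C → rt; dark
Reagents that add atoms: none
Why: Fluoride desilylation; the polyene and the stereocenter are inert to it.

**Step 7**
Reactants: 10
Product: 11, (2S,3E,5E,7E,9E)-2,4,6-trimethyl-10-phenyldeca-3,5,7,9-tetraenal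
Conditions: Dess–Martin periodinane, NaHCO3, CH2Cl2, 0 °C; short filtration, used cold and at once
Reagents that add atoms: none
Why: Dess–Martin oxidation under buffered, base‑free conditions; the β,γ‑unsaturated α‑methyl aldehyde is made without epimerisation or conjugation only if it is not stored or chromatographed.

**Step 8** (reagent preparation)
Reactants: 12, methyl 2-[bis(2,2,2-trifluoroethoxy)phosphoryl]acetate; 13, iodoethane
Product: 14, methyl 2-[bis(2,2,2-trifluoroethoxy)phosphoryl]butanoate (racemic)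
Conditions: NaH, THF/DMSO, 0 °C; then EtI, rt
Reagents that add atoms: iodoethane (13), CCI
Why: SN2 C‑alkylation of the phosphonoacetate anion; one equivalent of base limits dialkylation.

**Step 9**
Reactants: 11; 14
Product: 15, methyl (2Z,4S,5E,7E,9E,11E)-2-ethyl-4,6,8-trimethyl-12-phenyldodeca-2,5,7,9,11-pentaenoate
Conditions: 14 (1.3 eq), KHMDS (1.2 eq), 18‑crown‑6, THF, −78 °C; then 11, −78 °C
Reagents that add atoms: 14, CCC(C(=O)OC)P(=O)(OCC(F)(F)F)OCC(F)(F)F
Why: Still–Gennari olefination; the trifluoroethyl phosphonate with a dissociated potassium counter‑ion gives kinetic Z‑selectivity, placing the ester carbon cis to the C4 chain, and the pre‑formed weakly basic anion at −78 °C leaves the α‑stereocenter intact.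

**Step 10**
Reactants: 15
Product: 16, (2Z,4S,5E,7E,9E,11E)-2-ethyl-4,6,8-trimethyl-12-phenyldodeca-2,5,7,9,11-pentaen-1-ol
Conditions: DIBAL‑H (2.5 eq), CH2Cl2, −78 °C
Reagents that add atoms: none
Why: 1,2‑Reduction of the enoate to the allylic alcohol with retention of the Z geometry.

**Step 11**
Reactants: 16; 17, methyl 2-(triphenylphosphoranylidene)propanoate
Product: 18, methyl (2E,4Z,6S,7E,9E,11E,13E)-4-ethyl-2,6,8,10-trimethyl-14-phenyltetradeca-2,4,7,9,11,13-hexaenoate
Conditions: activated MnO2 (excess), 17 (2 eq), CH2Cl2, rt → 40 °C; dark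
Reagents that add atoms: 17, COC(=O)C(C)=P(c1ccccc1)(c1ccccc1)c1ccccc1
Why: Tandem allylic oxidation–Wittig olefination; the Z‑enal is trapped in situ before it can isomerise, the stabilised ylide gives the E‑tiglate, and the neutral medium spares the bis‑allylic C6–H.

**Step 12** (key step)
Reactants: 18
Product: 19, methyl (1R,3aR,4R,5S,7aS)-3-ethyl-1,4,5,7-tetramethyl-5-[(1E,3E)-4-phenylbuta-1,3-dien-1-yl]-3a,4,5,7a-tetrahydro-1H-indene-4-carboxylate (trans ring fusion)
Conditions: PhMe (5 mM), BHT (cat.), degassed, 100 °C, dark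
Reagents that add atoms: none
Why: Intramolecular Diels–Alder reaction of the C7–C10 (E,E)-diene with the C2=C3 (E)-dienophile through the ester‑endo, tether‑anti transition state, which gives the trans fusion.
- Facial control: C6–H eclipses the C7=C8 bond to avoid A(1,3) strain with the C8 methyl, so the tethered dienophile adds anti to the C6 methyl. This puts C1‑Me trans to the C7a–C7 bond.
- Geometry transfer: suprafacial addition carries the E‑dienophile into CO2Me cis to H‑3a, and the E,E‑diene into dienyl (outside) cis to CO2Me and trans to H‑7a.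
- Tether: the Z‑C4=C5 alkene is what allows the three‑atom tether to close to the cyclopentene.

**Step 13**
Reactants: 19
Product: 20, 22‑nor‑zyggomphic acid B, (1R,3aR,4R,5S,7aS)-3-ethyl-1,4,5,7-tetramethyl-5-[(1E,3E)-4-phenylbuta-1,3-dien-1-yl]-3a,4,5,7a-tetrahydro-1H-indene-4-carboxylic acid
Conditions: n‑PrSLi, HMPA, rt; then aq. citric acid
Reagents that add atoms: none
Why: SN2 (BAl2) O‑demethylation by thiolate at the methyl carbon, so the hindrance of the carbonyl flanked by two quaternary carbons does not matter; there is no epimerisable centre and the unactivated diene and alkenes do not react with thiolate.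

## Compound list

1 | methyl (R)-3-hydroxy-2-methylpropanoate ((R)-Roche ester) | COC(=O)[C@H](C)CO | starting material
2 | tert‑butyldimethylsilyl chloride | CC(C)(C)[Si](C)(C)Cl | starting material
3 | methyl (R)-3-[(tert‑butyldimethylsilyl)oxy]-2-methylpropanoate | COC(=O)[C@H](C)CO[Si](C)(C)C(C)(C)C | intermediate
4 | (R)-3-[(tert‑butyldimethylsilyl)oxy]-2-methylpropanal | O=C[C@H](C)CO[Si](C)(C)C(C)(C)C | intermediate
5 | 2-(triphenylphosphoranylidene)propanal | CC(C=O)=P(c1ccccc1)(c1ccccc1)c1ccccc1 | starting material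
6 | (S,E)-5-[(tert‑butyldimethylsilyl)oxy]-2,4-dimethylpent-2-enal | O=C/C(C)=C/[C@H](C)CO[Si](C)(C)C(C)(C)C | intermediate
7 | (2E,4E,6S)-7-[(tert‑butyldimethylsilyl)oxy]-2,4,6-trimethylhepta-2,4-dienal | O=C/C(C)=C/C(C)=C/[C@H](C)CO[Si](C)(C)C(C)(C)C | intermediate
8 | diethyl [(E)-3-phenylprop-2-en-1-yl]phosphonate | CCOP(=O)(OCC)C/C=C/c1ccccc1 | starting material
9 | tert‑butyldimethyl{[(2S,3E,5E,7E,9E)-2,4,6-trimethyl-10-phenyldeca-3,5,7,9-tetraen-1-yl]oxy}silane | CC(C)(C)[Si](C)(C)OC[C@@H](C)/C=C(C)/C=C(C)/C=C/C=C/c1ccccc1 | intermediate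
10 | (2S,3E,5E,7E,9E)-2,4,6-trimethyl-10-phenyldeca-3,5,7,9-tetraen-1-ol | OC[C@@H](C)/C=C(C)/C=C(C)/C=C/C=C/c1ccccc1 | intermediate
11 | (2S,3E,5E,7E,9E)-2,4,6-trimethyl-10-phenyldeca-3,5,7,9-tetraenal | O=C[C@@H](C)/C=C(C)/C=C(C)/C=C/C=C/c1ccccc1 | intermediate
12 | methyl 2-[bis(2,2,2-trifluoroethoxy)phosphoryl]acetate | COC(=O)CP(=O)(OCC(F)(F)F)OCC(F)(F)F | starting material
13 | iodoethane | CCI | starting material
14 | methyl 2-[bis(2,2,2-trifluoroethoxy)phosphoryl]butanoate (racemic) | CCC(C(=O)OC)P(=O)(OCC(F)(F)F)OCC(F)(F)F | intermediate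
15 | methyl (2Z,4S,5E,7E,9E,11E)-2-ethyl-4,6,8-trimethyl-12-phenyldodeca-2,5,7,9,11-pentaenoate | COC(=O)/C(CC)=C\[C@@H](C)/C=C(C)/C=C(C)/C=C/C=C/c1ccccc1 | intermediate
16 | (2Z,4S,5E,7E,9E,11E)-2-ethyl-4,6,8-trimethyl-12-phenyldodeca-2,5,7,9,11-pentaen-1-ol | OC/C(CC)=C\[C@@H](C)/C=C(C)/C=C(C)/C=C/C=C/c1ccccc1 | intermediate
17 | methyl 2-(triphenylphosphoranylidene)propanoate | COC(=O)C(C)=P(c1ccccc1)(c1ccccc1)c1ccccc1 | starting material
18 | methyl (2E,4Z,6S,7E,9E,11E,13E)-4-ethyl-2,6,8,10-trimethyl-14-phenyltetradeca-2,4,7,9,11,13-hexaenoate | COC(=O)/C(C)=C/C(CC)=C\[C@@H](C)/C=C(C)/C=C(C)/C=C/C=C/c1ccccc1 | intermediate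
19 | methyl (1R,3aR,4R,5S,7aS)-3-ethyl-1,4,5,7-tetramethyl-5-[(1E,3E)-4-phenylbuta-1,3-dien-1-yl]-3a,4,5,7a-tetrahydro-1H-indene-4-carboxylate | CCC1=C[C@@H](C)[C@@H]2C(C)=C[C@](C)(/C=C/C=C/c3ccccc3)[C@](C)(C(=O)OC)[C@@H]12 | intermediate
20 | 22‑nor‑zyggomphic acid B | CCC1=C[C@@H](C)[C@@H]2C(C)=C[C@](C)(/C=C/C=C/c3ccccc3)[C@](C)(C(=O)O)[C@@H]12 | target

## Step count

Total steps: 13.
Longest linear sequence: 12 steps (1 → 20 via steps 1–7 and 9–13; step 8 is a one‑step side branch).

## Steps most likely to fail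

1. **Step 12 (IMDA).** The Z‑alkene in the three‑atom tether makes the trans‑fused transition state strained. A [1,5]‑H shift of the bis‑allylic C6–H into conjugation, or a cis‑fused adduct, could compete.
 Fallback: use a saturated tether. Aldol of 11 with the lithium enolate of methyl butanoate gives a C5‑silyloxy, C4‑H(Et) tether, and the same DIBAL and MnO2/Wittig end‑game gives an sp3‑tethered triene ester. Run the IMDA on that, then introduce the C2=C3 alkene after ring formation by regioselective syn‑elimination (Burgess or Chugaev) of the ring carbinol.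

2. **Step 9 (with step 7).** Aldehyde 11 is β,γ‑unsaturated and α‑stereogenic, so it can epimerise or slip into conjugation with the tetraene during oxidation or olefination.
 Fallback: move the polyene to the end by cross‑coupling. From 4, make the methyl alkyne (Corey–Fuchs/MeI) and the (E)-vinyl iodide TBSOCH2–CH(Me)–CH=C(Me)I (Cp2Zr(H)Cl, then I2). Carry this smaller, less conjugation‑prone iodo‑aldehyde through steps 6–11, then attach the phenyltrienyl unit by Negishi carboalumination of (3E,5E)-6-phenylhexa-3,5-dien-1-yne and Pd coupling to reach 18.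

3. **Step 11 (oxidation–Wittig).** The Z‑2‑ethyl enal may isomerise to E (which cannot cyclise) or react sluggishly with the α‑methyl ylide.
 Fallback: avoid the Z‑enal. Convert 11 to the (Z)-vinyl iodide with Ph3P=C(I)Et (Stork–Zhao type), then form C3–C4 by Suzuki coupling with methyl (E)-2-methyl-3-(pinacolboryl)acrylate with retention, giving 18 directly.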